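## Retrosynthetic overview

1. Numbering runs from C1 (alkyne CH) to C15 (CH3). Late disconnections: C3=C4 by Z-selective enyne cross-metathesis; C5–C6 (allyl) and C13–C14 (ethyl) by chelation-controlled additions to aldehydes held on the ring oxygen; C13–Br by SN2 inversion of the carbinol.
2. Core disconnection: the bond from the ring O to C12. It is made by an acid-triggered oxirane-to-oxirane relay on the C2-symmetric (S,S)-bis-epoxide of (Z)-octa-1,4,7-triene (C6–C13), terminated by pivalic acid at C6.
3. Enabling feature: in the oxepene ring (O, C7–C12) both O-bearing carbons C7 and C12 carry a hetero-substituted exocyclic carbon (C6–OAc, C13–Br) and are joined by the same cis CH2–CH=CH–CH2 bridge (C8–C11). The C6–C13 core therefore has latent C2 symmetry. Retention at C7 plus inversion at C12 turns the (S,S) pair into the cis-2,7 ring and tells the two arms apart.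
4. The bis-epoxide comes from Z-selective homometathesis of (S)-1-chloropent-4-en-2-ol, itself from (S)-epichlorohydrin and vinylmagnesium bromide. One cheap stereocentre is thus the source of all four.
5. Ring order: two temporary oxirane rings (step 3), then the oxepene ring (step 4), which consumes both oxiranes. No further ring is formed.

Key step: step 4

Remark: the C=C inside the seven-membered ring can only be cis, so ring SMILES carry no geometry mark for it.

## Route

Step 1
Reactants: 1 (S)-epichlorohydrin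
Product: 2 (2S)-1-chloropent-4-en-2-ol
Conditions: CH2=CHMgBr, CuI (10 mol %), THF, −40 to −20 °C; then H2O
Reagents that add atoms: vinylmagnesium bromide, C=C[Mg]Br
Why: Copper-catalysed Grignard opening of a terminal epoxide (SN2 at the unsubstituted ring carbon) is faster than attack at CH2Cl and does not touch the C–O stereocentre, so the (S) centre of 1 becomes the (S) carbinol of 2.

Step 2
Reactants: 2 (2S)-1-chloropent-4-en-2-ol (two molecules)
Product: 3 (2S,4Z,7S)-1,8-dichlorooct-4-ene-2,7-diol
Conditions: Ru(κ2-NO3)(=CH-C6H4-2-O-i-Pr)(C^C-NHC), C^C-NHC = cyclometalated 1-(1-adamantyl)-3-(2,6-diisopropylphenyl)imidazolidin-2-ylidene (2 mol %), THF, 35 °C, static vacuum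
Reagents that add atoms: none
Why: Z-selective olefin homometathesis of a terminal alkene, for which this cyclometalated ruthenium catalyst class tolerates free OH and alkyl chloride, joins two identical (S) units into the C2-symmetric diol and sets the cis C9=C10 bond under kinetic control while ethene escapes.

Step 3
Reactants: 3 (2S,4Z,7S)-1,8-dichlorooct-4-ene-2,7-diol
Product: 4 (2S,2'S)-2,2'-[(2Z)-but-2-ene-1,4-diyl]bis(oxirane)
Conditions: NaOH (powdered), Et2O, 0 °C to rt
Reagents that add atoms: none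
Why: The twofold intramolecular Williamson reaction (3-exo-tet) of the chlorohydrins displaces only the primary chlorides, so both C–O stereocentres stay (S).

Step 4
Reactants: 4 (2S,2'S)-2,2'-[(2Z)-but-2-ene-1,4-diyl]bis(oxirane); 5 pivalic acid
Product: 7 [(2S,7R)-7-(hydroxymethyl)-2,3,6,7-tetrahydrooxepin-2-yl]methyl pivalate, via bicyclic epoxonium ion 6 (not isolated)
Conditions: 5 (1.2 equiv), BF3·OEt2 (20 mol %), CH2Cl2, 0.01 M, slow addition of 4, −40 to 0 °C
Reagents that add atoms: none
Why: Proposed new method: the acid activates either of the two homotopic oxiranes, the oxygen of the other oxirane attacks its inner carbon (future C12) with inversion to give the 1-oxoniabicyclo[5.1.0]octene ion 6, and pivalic acid opens the strained oxiranium part of 6 at its primary CH2 (future C6); should acidolysis at that CH2 come first, the freed secondary OH closes the same O–C12 bond, so both orders converge on 7. The closest known reaction types are BF3·OEt2-promoted polyepoxide oxacyclisations through epoxonium ions (which build oxepanes), capture of epoxonium ions by an added carboxylic acid, and the 7-exo cyclisation of cis-olefinic hydroxy epoxides to oxepenes. The oxepene ring closes in the 7-exo-tet mode, helped by the cis C9=C10 bond, which removes two rotors and holds the two oxiranes within reach of each other. No stereocentre is made from nothing: C7 keeps its C–O bond and C12 is inverted by the SN2 opening, so the (S,S) pair of 4 can only give the cis-2,7 ring, and the C2 axis makes both directions give the same enantiomer with differentiated arms (CH2OPiv at C7, CH2OH at C12). The step needs exo over 8-endo attack (acid activation places more positive charge on the secondary carbon and the smaller ring forms faster), capture at the primary rather than the secondary oxiranium carbons (steric SN2 preference), and ring closure ahead of a second acidolysis or oligomerisation (high dilution, near-stoichiometric acid, cis-alkene preorganisation).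

Step 5
Reactants: 7 [(2S,7R)-7-(hydroxymethyl)-2,3,6,7-tetrahydrooxepin-2-yl]methyl pivalate
Product: 8 [(2S,7R)-7-formyl-2,3,6,7-tetrahydrooxepin-2-yl]methyl pivalate
Conditions: Dess–Martin periodinane, CH2Cl2, 0 °C to rt
Reagents that add atoms: none
Why: Dess–Martin oxidation works under neutral conditions, which avoids epimerisation of the α-alkoxy aldehyde and leaves the pivalate and the ring alkene untouched.

Step 6
Reactants: 8 [(2S,7R)-7-formyl-2,3,6,7-tetrahydrooxepin-2-yl]methyl pivalate
Product: 9 {(2S,7R)-7-[(1R)-1-hydroxypropyl]-2,3,6,7-tetrahydrooxepin-2-yl}methyl pivalate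
Conditions: MgBr2·OEt2, CH2Cl2, −78 °C; EtMgBr (1.2 equiv), −78 °C; then H2O
Reagents that add atoms: ethylmagnesium bromide, CC[Mg]Br
Why: In this chelation-controlled Grignard addition (Cram chelate model) magnesium ties the aldehyde oxygen to the ring oxygen and ethyl attacks from the face of the C12 hydrogen to give the syn (1R) carbinol, while the hindered pivalate is inert at −78 °C.

Step 7
Reactants: 9 {(2S,7R)-7-[(1R)-1-hydroxypropyl]-2,3,6,7-tetrahydrooxepin-2-yl}methyl pivalate
Product: 10 {(2S,7R)-7-[(1S)-1-bromopropyl]-2,3,6,7-tetrahydrooxepin-2-yl}methyl pivalate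
Conditions: CBr4, P(n-Oct)3, toluene, 70 °C
Reagents that add atoms: carbon tetrabromide, BrC(Br)(Br)Br
Why: Appel-type bromination via the alkoxyphosphonium salt is an SN2 displacement, so the (1R) carbinol gives the (1S) bromide with inversion, and the P(n-Oct)3/CBr4/hot toluene variant is the established one for hindered carbinols next to a medium-ring ether oxygen.

Step 8
Reactants: 10 {(2S,7R)-7-[(1S)-1-bromopropyl]-2,3,6,7-tetrahydrooxepin-2-yl}methyl pivalate
Product: 11 {(2S,7R)-7-[(1S)-1-bromopropyl]-2,3,6,7-tetrahydrooxepin-2-yl}methanol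
Conditions: DIBAL-H (2.2 equiv), CH2Cl2, −78 °C; then H2O
Reagents that add atoms: none
Why: Reductive ester cleavage with DIBAL-H at low temperature removes the pivalate without base, so the secondary bromide is neither eliminated nor displaced.

Step 9
Reactants: 11 {(2S,7R)-7-[(1S)-1-bromopropyl]-2,3,6,7-tetrahydrooxepin-2-yl}methanol
Product: 12 (2S,7R)-7-[(1S)-1-bromopropyl]-2,3,6,7-tetrahydrooxepine-2-carbaldehyde
Conditions: Dess–Martin periodinane, CH2Cl2, 0 °C to rt
Reagents that add atoms: none
Why: Dess–Martin oxidation gives the α-alkoxy aldehyde under neutral conditions without epimerisation at C7 and without touching the bromide or the alkene.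

Step 10
Reactants: 12 (2S,7R)-7-[(1S)-1-bromopropyl]-2,3,6,7-tetrahydrooxepine-2-carbaldehyde
Product: 13 (1S)-1-{(2S,7R)-7-[(1S)-1-bromopropyl]-2,3,6,7-tetrahydrooxepin-2-yl}but-3-en-1-ol
Conditions: MgBr2·OEt2 (3 equiv), allylSnBu3, CH2Cl2, −78 to −20 °C; then H2O
Reagents that add atoms: allyltributylstannane, C=CC[Sn](CCCC)(CCCC)CCCC
Why: In this Keck-type chelation-controlled allylation MgBr2 forms the five-membered chelate between aldehyde oxygen and ring oxygen and the stannane attacks from the face of the C7 hydrogen, which gives the syn (1S) homoallylic alcohol.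

Step 11
Reactants: 13 (1S)-1-{(2S,7R)-7-[(1S)-1-bromopropyl]-2,3,6,7-tetrahydrooxepin-2-yl}but-3-en-1-ol
Product: 14 (1S)-1-{(2S,7R)-7-[(1S)-1-bromopropyl]-2,3,6,7-tetrahydrooxepin-2-yl}but-3-en-1-yl acetate
Conditions: Ac2O, pyridine, DMAP (cat.), CH2Cl2, 0 °C to rt
Reagents that add atoms: acetic anhydride, CC(=O)OC(C)=O
Why: DMAP-catalysed acetylation acylates the only free hydroxyl at oxygen, so C6 keeps its configuration.

Step 12
Reactants: 15 (triisopropylsilyl)acetylene; 16 vinyl bromide
Product: 17 (but-3-en-1-yn-1-yl)triisopropylsilane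
Conditions: PdCl2(PPh3)2 (2 mol %), CuI (4 mol %), Et3N, THF, 0 °C to rt
Reagents that add atoms: none
Why: Sonogashira coupling of a terminal alkyne with a vinyl halide gives the silyl-capped conjugated enyne in one step.

Step 13
Reactants: 14 (1S)-1-{(2S,7R)-7-[(1S)-1-bromopropyl]-2,3,6,7-tetrahydrooxepin-2-yl}but-3-en-1-yl acetate; 17 (but-3-en-1-yn-1-yl)triisopropylsilane
Product: 18 (1S,3Z)-1-{(2S,7R)-7-[(1S)-1-bromopropyl]-2,3,6,7-tetrahydrooxepin-2-yl}-6-(triisopropylsilyl)hex-3-en-5-yn-1-yl acetate
Conditions: 17 (4 equiv), second-generation Grubbs catalyst RuCl2(=CHPh)(PCy3)(SIMes) (10 mol %), benzene, 60 °C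
Reagents that add atoms: none
Why: Olefin cross-metathesis of a terminal alkene with a silyl-capped conjugated enyne, a pairing known to favour the Z-enyne under kinetic control, engages only the monosubstituted alkene because the unstrained 1,2-disubstituted ring alkene is a poor substrate.

Step 14
Reactants: 18 (1S,3Z)-1-{(2S,7R)-7-[(1S)-1-bromopropyl]-2,3,6,7-tetrahydrooxepin-2-yl}-6-(triisopropylsilyl)hex-3-en-5-yn-1-yl acetate
Product: 19 (1S,3Z)-1-{(2S,7R)-7-[(1S)-1-bromopropyl]-2,3,6,7-tetrahydrooxepin-2-yl}hex-3-en-5-yn-1-yl acetate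
Conditions: Bu4NF, AcOH, THF, 0 °C
Reagents that add atoms: none
Why: Fluoride-induced protodesilylation of the alkynylsilane, buffered with acetic acid so that the acetate and the secondary bromide survive, should deliver the target.

## Compound list

1 | (S)-epichlorohydrin, (2S)-2-(chloromethyl)oxirane | ClC[C@@H]1CO1 | starting material
2 | (2S)-1-chloropent-4-en-2-ol | ClC[C@@H](O)CC=C | intermediate
3 | (2S,4Z,7S)-1,8-dichlorooct-4-ene-2,7-diol | ClC[C@@H](O)C/C=C\C[C@H](O)CCl | intermediate
4 | (2S,2'S)-2,2'-[(2Z)-but-2-ene-1,4-diyl]bis(oxirane) | C1O[C@H]1C/C=C\C[C@H]1CO1 | intermediate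
5 | pivalic acid | CC(C)(C)C(=O)O | starting material
6 | (2R,7S)-2-(hydroxymethyl)-1-oxoniabicyclo[5.1.0]oct-4-ene (cation, not isolated) | OC[C@H]1CC=CC[C@H]2C[O+]12 | intermediate
7 | [(2S,7R)-7-(hydroxymethyl)-2,3,6,7-tetrahydrooxepin-2-yl]methyl pivalate | CC(C)(C)C(=O)OC[C@@H]1CC=CC[C@H](CO)O1 | intermediate
8 | [(2S,7R)-7-formyl-2,3,6,7-tetrahydrooxepin-2-yl]methyl pivalate | CC(C)(C)C(=O)OC[C@@H]1CC=CC[C@H](C=O)O1 | intermediate
9 | {(2S,7R)-7-[(1R)-1-hydroxypropyl]-2,3,6,7-tetrahydrooxepin-2-yl}methyl pivalate | CC(C)(C)C(=O)OC[C@@H]1CC=CC[C@H]([C@H](O)CC)O1 | intermediate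
10 | {(2S,7R)-7-[(1S)-1-bromopropyl]-2,3,6,7-tetrahydrooxepin-2-yl}methyl pivalate | CC(C)(C)C(=O)OC[C@@H]1CC=CC[C@H]([C@@H](Br)CC)O1 | intermediate
11 | {(2S,7R)-7-[(1S)-1-bromopropyl]-2,3,6,7-tetrahydrooxepin-2-yl}methanol | OC[C@@H]1CC=CC[C@H]([C@@H](Br)CC)O1 | intermediate
12 | (2S,7R)-7-[(1S)-1-bromopropyl]-2,3,6,7-tetrahydrooxepine-2-carbaldehyde | O=C[C@@H]1CC=CC[C@H]([C@@H](Br)CC)O1 | intermediate
13 | (1S)-1-{(2S,7R)-7-[(1S)-1-bromopropyl]-2,3,6,7-tetrahydrooxepin-2-yl}but-3-en-1-ol | C=CC[C@H](O)[C@@H]1CC=CC[C@H]([C@@H](Br)CC)O1 | intermediate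
14 | (1S)-1-{(2S,7R)-7-[(1S)-1-bromopropyl]-2,3,6,7-tetrahydrooxepin-2-yl}but-3-en-1-yl acetate | C=CC[C@H](OC(C)=O)[C@@H]1CC=CC[C@H]([C@@H](Br)CC)O1 | intermediate
15 | (triisopropylsilyl)acetylene | C#C[Si](C(C)C)(C(C)C)C(C)C | starting material
16 | vinyl bromide | C=CBr | starting material
17 | (but-3-en-1-yn-1-yl)triisopropylsilane | C=CC#C[Si](C(C)C)(C(C)C)C(C)C | intermediate
18 | (1S,3Z)-1-{(2S,7R)-7-[(1S)-1-bromopropyl]-2,3,6,7-tetrahydrooxepin-2-yl}-6-(triisopropylsilyl)hex-3-en-5-yn-1-yl acetate | CC(C)[Si](C#C/C=C\C[C@H](OC(C)=O)[C@@H]1CC=CC[C@H]([C@@H](Br)CC)O1)(C(C)C)C(C)C | intermediate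
19 | (1S,3Z)-1-{(2S,7R)-7-[(1S)-1-bromopropyl]-2,3,6,7-tetrahydrooxepin-2-yl}hex-3-en-5-yn-1-yl acetate | C#C/C=C\C[C@H](OC(C)=O)[C@@H]1CC=CC[C@H]([C@@H](Br)CC)O1 | target

Total step count: 14. Longest linear sequence: 13 (steps 1–11, 13, 14).

## Steps most likely to fail

**Step 4.** Four processes could spoil the relay:
- a second acidolysis or cationic oligomerisation outrunning ring closure;
- attack at the terminal carbon (8-endo);
- attack of pivalic acid at a secondary carbon;
- acid-induced rearrangement of an oxirane to a carbonyl compound.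

The fallback sets out from 4 and comes back at 7. It gives up the relay for two separate known reactions.
- One oxirane of 4 is opened at its CH2 with caesium pivalate (CsO2CCMe3, pivalic acid, DMF, 50 °C, run to partial conversion, unreacted 4 recycled). This is a standard carboxylate opening of a terminal epoxide. It gives (2S,4Z)-2-hydroxy-6-[(2S)-oxiran-2-yl]hex-4-en-1-yl pivalate F1, which is isolated.
- (Bu3Sn)2O in refluxing toluene converts it into (2S,4Z)-6-[(2S)-oxiran-2-yl]-2-[(tributylstannyl)oxy]hex-4-en-1-yl pivalate F2.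
- Zn(OTf)2 then promotes the known 7-exo cyclisation of cis-olefinic stannyloxy epoxides to [(2S,7R)-7-{[(tributylstannyl)oxy]methyl}-2,3,6,7-tetrahydrooxepin-2-yl]methyl pivalate F3, which is hydrolysed on work-up to 7.

**Step 13.** Possible failures are erosion of the Z geometry by secondary metathesis, homodimerisation of 14, and catalyst deactivation by the enyne. The fallback sets out from 12 and comes back at 18. It builds the Z-alkene by alkyne reduction instead of metathesis.
- Chelation-controlled propargylation of 12 with allenyltributylstannane and MgBr2·OEt2 gives (1S)-1-{(2S,7R)-7-[(1S)-1-bromopropyl]-2,3,6,7-tetrahydrooxepin-2-yl}but-3-yn-1-ol F4.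
- Acetylation (Ac2O, pyridine) gives (1S)-1-{(2S,7R)-7-[(1S)-1-bromopropyl]-2,3,6,7-tetrahydrooxepin-2-yl}but-3-yn-1-yl acetate F5.
- N-Iodosuccinimide with AgNO3 gives (1S)-1-{(2S,7R)-7-[(1S)-1-bromopropyl]-2,3,6,7-tetrahydrooxepin-2-yl}-4-iodobut-3-yn-1-yl acetate F6.
- Diimide (2-nitrobenzenesulfonohydrazide, Et3N) reduces the iodoalkyne to (1S,3Z)-1-{(2S,7R)-7-[(1S)-1-bromopropyl]-2,3,6,7-tetrahydrooxepin-2-yl}-4-iodobut-3-en-1-yl acetate F7.
- Sonogashira coupling with 15 (PdCl2(PPh3)2, CuI, Et3N), which keeps the alkene geometry, gives 18.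

**Step 7.** Possible failures are participation of the ring oxygen (leading to retention or ring expansion through an oxiranium ion) and elimination at the hot phosphonium stage. The fallback sets out from 9 and comes back at 10. It separates activation from substitution.
- Chloromethanesulfonyl chloride and 2,6-lutidine (CH2Cl2, 0 °C) give {(2S,7R)-7-[(1R)-1-{[(chloromethyl)sulfonyl]oxy}propyl]-2,3,6,7-tetrahydrooxepin-2-yl}methyl pivalate F8.
- This isolated, highly reactive sulfonate is displaced by LiBr (DMF, rt) with inversion to 10.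

## Further compounds

F1 | step 4 | (2S,4Z)-2-hydroxy-6-[(2S)-oxiran-2-yl]hex-4-en-1-yl pivalate | CC(C)(C)C(=O)OC[C@@H](O)C/C=C\C[C@H]1CO1
F2 | step 4 | (2S,4Z)-6-[(2S)-oxiran-2-yl]-2-[(tributylstannyl)oxy]hex-4-en-1-yl pivalate | CC(C)(C)C(=O)OC[C@@H](O[Sn](CCCC)(CCCC)CCCC)C/C=C\C[C@H]1CO1
F3 | step 4 | [(2S,7R)-7-{[(tributylstannyl)oxy]methyl}-2,3,6,7-tetrahydrooxepin-2-yl]methyl pivalate | CC(C)(C)C(=O)OC[C@@H]1CC=CC[C@H](CO[Sn](CCCC)(CCCC)CCCC)O1
F4 | step 13 | (1S)-1-{(2S,7R)-7-[(1S)-1-bromopropyl]-2,3,6,7-tetrahydrooxepin-2-yl}but-3-yn-1-ol | C#CC[C@H](O)[C@@H]1CC=CC[C@H]([C@@H](Br)CC)O1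
F5 | step 13 | (1S)-1-{(2S,7R)-7-[(1S)-1-bromopropyl]-2,3,6,7-tetrahydrooxepin-2-yl}but-3-yn-1-yl acetate | C#CC[C@H](OC(C)=O)[C@@H]1CC=CC[C@H]([C@@H](Br)CC)O1
F6 | step 13 | (1S)-1-{(2S,7R)-7-[(1S)-1-bromopropyl]-2,3,6,7-tetrahydrooxepin-2-yl}-4-iodobut-3-yn-1-yl acetate | IC#CC[C@H](OC(C)=O)[C@@H]1CC=CC[C@H]([C@@H](Br)CC)O1
F7 | step 13 | (1S,3Z)-1-{(2S,7R)-7-[(1S)-1-bromopropyl]-2,3,6,7-tetrahydrooxepin-2-yl}-4-iodobut-3-en-1-yl acetate | I/C=C\C[C@H](OC(C)=O)[C@@H]1CC=CC[C@H]([C@@H](Br)CC)O1
F8 | step 7 | {(2S,7R)-7-[(1R)-1-{[(chloromethyl)sulfonyl]oxy}propyl]-2,3,6,7-tetrahydrooxepin-2-yl}methyl pivalate | CC(C)(C)C(=O)OC[C@@H]1CC=CC[C@H]([C@H](OS(=O)(=O)CCl)CC)O1
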